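The lactone is disconnected at the C5–O1 bond (ring numbered O1, C2 carbonyl, C3, C4, C5; C6 is the benzylic CH2 on C4, C7 the carbinol carbon on C3). C5 is a methylene that touches only C4 and O1 and lies γ to the C2 carboxyl, so it is carried as a plain methyl group. One palladium-catalysed, carboxylate-directed C–H oxidation of that methyl group forms C5–O1 and closes the five-membered ring. Its substrate is the open-chain (2S,3R)-2-[(S)-aryl(silyloxy)methyl]-4-aryl-3-methylbutanoic acid, with all three stereocentres set by catalytic conjugate methylation and an auxiliary-controlled syn aldol, and with both phenols as acetates so that the arenes resist the oxidant.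

Key step: step 11

Remark on structures: the target is (3S,4R) in the ring and (S) at C7. Acid 21 carries the same three centres as (2S,3R) and (S) at the carbinol carbon, and the (S)-oxazolidinone is the correct antipode for the syn aldol.

Remark on protecting groups: the phenols travel as benzyl ethers through the Grignard, hydroxide and peroxide steps, which aryl esters would not survive. They are exchanged for acetates before the key step, and the hydrogenolysis is done while C7–O is silylated.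

Assumption: (R)-Tol-BINAP is taken as the ligand enantiomer that sends methyl to the Re face of the β-carbon of enoate 4; should a first run show the opposite sense, the (S)-ligand is used and nothing else changes.

Step 1
Reactants: 1 eugenol
Product: 2 4-allyl-1-(benzyloxy)-2-methoxybenzene
Conditions: BnBr, K2CO3, DMF, rt
Reagents that add atoms: benzyl bromide, BrCc1ccccc1
Why: Williamson ether synthesis on the phenoxide; the benzyl ether withstands the Grignard, hydroxide and peroxide steps that follow.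

Step 2
Reactants: 2 4-allyl-1-(benzyloxy)-2-methoxybenzene; 3 methyl acrylate
Product: 4 methyl (E)-4-[4-(benzyloxy)-3-methoxyphenyl]but-2-enoate
Conditions: 3 (3 equiv), second-generation Hoveyda–Grubbs catalyst RuCl2(H2IMes)(=CH-C6H4-2-O-i-Pr) (2 mol %), CH2Cl2, 40 °C
Reagents that add atoms: none
Why: Olefin cross-metathesis between a terminal allylarene and an electron-poor acrylate used in excess, which should pair the two alkenes selectively and give the (E)-enoate with loss of ethene.

Step 3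
Reactants: 4 methyl (E)-4-[4-(benzyloxy)-3-methoxyphenyl]but-2-enoate
Product: 6 methyl (R)-4-[4-(benzyloxy)-3-methoxyphenyl]-3-methylbutanoate, via magnesium enolate 5 (not isolated)
Conditions: MeMgBr, CuI (2 mol %), (R)-Tol-BINAP (3 mol %), t-BuOMe, −20 °C; aq. NH4Cl
Reagents that add atoms: methylmagnesium bromide, C[Mg]Br
Why: Copper-catalysed asymmetric conjugate addition of a Grignard reagent to an (E)-enoate, in which the CuI–Tol-BINAP complex delivers methyl to the Re face of the β-carbon and so sets the (R) centre that becomes C4 of the lactone.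

Step 4
Reactants: 6 methyl (R)-4-[4-(benzyloxy)-3-methoxyphenyl]-3-methylbutanoate
Product: 7 (R)-4-[4-(benzyloxy)-3-methoxyphenyl]-3-methylbutanoic acid
Conditions: LiOH, THF/MeOH/H2O, rt; then 1 M HCl
Reagents that add atoms: lithium hydroxide (hydroxide oxygen), [Li+].[OH-]
Why: Saponification of a methyl ester, which leaves the non-acidic β-stereocentre untouched.

Step 5
Reactants: 7 (R)-4-[4-(benzyloxy)-3-methoxyphenyl]-3-methylbutanoic acid; 8 (S)-4-benzyloxazolidin-2-one
Product: 10 (S)-4-benzyl-3-[(R)-4-[4-(benzyloxy)-3-methoxyphenyl]-3-methylbutanoyl]oxazolidin-2-one, via mixed pivalic anhydride 9 (not isolated)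
Conditions: t-BuCOCl, Et3N, THF, −20 °C; then LiCl, 8, rt
Reagents that add atoms: none
Why: N-acylation of the oxazolidinone through the mixed pivalic anhydride, activated by LiCl and Et3N, which needs no strong base.

Step 6
Reactants: 10 (S)-4-benzyl-3-[(R)-4-[4-(benzyloxy)-3-methoxyphenyl]-3-methylbutanoyl]oxazolidin-2-one; 11 4-(benzyloxy)-3-methoxybenzaldehyde
Product: 14 (S)-4-benzyl-3-[(2S,3R)-2-[(S)-[4-(benzyloxy)-3-methoxyphenyl](hydroxy)methyl]-4-[4-(benzyloxy)-3-methoxyphenyl]-3-methylbutanoyl]oxazolidin-2-one, via boron enolate 12 (not isolated), via boron aldolate 13 (not isolated)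
Conditions: Bu2BOTf, i-Pr2NEt, CH2Cl2, 0 °C; 11, −78 to 0 °C; pH 7 buffer, MeOH, H2O2, 0 °C
Reagents that add atoms: none
Why: Evans syn aldol reaction, in which the (Z)-dibutylboron enolate meets the aldehyde in a Zimmerman–Traxler chair on the face away from the auxiliary benzyl group and so sets C3 (S) and C7 (S) under reagent control, regardless of the existing C4 centre.

Step 7
Reactants: 14 (S)-4-benzyl-3-[(2S,3R)-2-[(S)-[4-(benzyloxy)-3-methoxyphenyl](hydroxy)methyl]-4-[4-(benzyloxy)-3-methoxyphenyl]-3-methylbutanoyl]oxazolidin-2-one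
Product: 16 (2S,3R)-2-[(S)-[4-(benzyloxy)-3-methoxyphenyl](hydroxy)methyl]-4-[4-(benzyloxy)-3-methoxyphenyl]-3-methylbutanoic acid, via peroxy acid 15 (not isolated)
Conditions: LiOH, H2O2, THF/H2O, 0 °C; then aq. Na2SO3; 1 M HCl to pH 3, 0 °C
Reagents that add atoms: hydrogen peroxide, OO
Why: Hydroperoxide cleavage of the N-acyl oxazolidinone, in which LiOOH attacks the exocyclic carbonyl selectively and sulfite reduces the peroxy acid, with no stereocentre touched at 0 °C.

Step 8
Reactants: 16 (2S,3R)-2-[(S)-[4-(benzyloxy)-3-methoxyphenyl](hydroxy)methyl]-4-[4-(benzyloxy)-3-methoxyphenyl]-3-methylbutanoic acid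
Product: 18 (2S,3R)-2-[(S)-[4-(benzyloxy)-3-methoxyphenyl][(tert-butyldimethylsilyl)oxy]methyl]-4-[4-(benzyloxy)-3-methoxyphenyl]-3-methylbutanoic acid, via silyl ester 17 (not isolated)
Conditions: TBSOTf (2.5 equiv), 2,6-lutidine, CH2Cl2, 0 °C; then MeOH/THF/H2O, K2CO3 (cat.), rt
Reagents that add atoms: tert-butyldimethylsilyl triflate, CC(C)(C)[Si](C)(C)OS(=O)(=O)C(F)(F)F
Why: Silylation of both the alcohol and the acid with the silyl triflate, followed by selective hydrolysis of the labile silyl ester, which leaves the secondary silyl ether in place.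

Step 9
Reactants: 18 (2S,3R)-2-[(S)-[4-(benzyloxy)-3-methoxyphenyl][(tert-butyldimethylsilyl)oxy]methyl]-4-[4-(benzyloxy)-3-methoxyphenyl]-3-methylbutanoic acid
Product: 19 (2S,3R)-2-[(S)-[(tert-butyldimethylsilyl)oxy](4-hydroxy-3-methoxyphenyl)methyl]-4-(4-hydroxy-3-methoxyphenyl)-3-methylbutanoic acid
Conditions: H2 (1 atm), Pd/C, EtOAc, rt
Reagents that add atoms: none
Why: Catalytic hydrogenolysis of the two aryl benzyl ethers, placed here because the C7–O bond is masked as a bulky silyl ether and should survive in an aprotic solvent, which the free benzylic alcohol would not.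

Step 10
Reactants: 19 (2S,3R)-2-[(S)-[(tert-butyldimethylsilyl)oxy](4-hydroxy-3-methoxyphenyl)methyl]-4-(4-hydroxy-3-methoxyphenyl)-3-methylbutanoic acid
Product: 21 (2S,3R)-4-(4-acetoxy-3-methoxyphenyl)-2-[(S)-(4-acetoxy-3-methoxyphenyl)[(tert-butyldimethylsilyl)oxy]methyl]-3-methylbutanoic acid, via mixed acetic anhydride 20 (not isolated)
Conditions: Ac2O, pyridine, CH2Cl2, 0 °C to rt; then THF/aq. NaHCO3, rt; pH 4
Reagents that add atoms: acetic anhydride, CC(=O)OC(C)=O
Why: Acetylation of both phenols with Ac2O and pyridine, the carboxyl group returning from its mixed anhydride on aqueous bicarbonate treatment, so that both rings are electron-poor for the oxidation that follows.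

Step 11
Reactants: 21 (2S,3R)-4-(4-acetoxy-3-methoxyphenyl)-2-[(S)-(4-acetoxy-3-methoxyphenyl)[(tert-butyldimethylsilyl)oxy]methyl]-3-methylbutanoic acid
Product: 22 (3S,4R)-4-(4-acetoxy-3-methoxybenzyl)-3-[(S)-(4-acetoxy-3-methoxyphenyl)[(tert-butyldimethylsilyl)oxy]methyl]dihydrofuran-2(3H)-one
Conditions: Pd(OAc)2 (10 mol %), N-acetylglycine (20 mol %), CsHCO3 (0.5 equiv), t-BuOOH (in decane, 2 equiv), (CF3)2CHOH, 60 °C
Reagents that add atoms: none
Why: Proposed new method: the carboxylate of 21 binds divalent palladium, and concerted metalation–deprotonation at the γ-methyl group (C5), assisted by the N-acetylglycine ligand, should give a six-membered palladacycle (Pd, O, C2, C3, C4, C5) that t-BuOOH oxidises to tetravalent palladium before C5–O1 reductive elimination releases the lactone and divalent palladium. The closest known reaction type is the palladium-catalysed C(sp3)–H lactonization of free aliphatic carboxylic acids with peroxide oxidants, which has not been shown on an acid that carries two aryl rings and a benzylic silyl ether. The single ring is closed in a 5-exo-tet sense, the carboxylate oxygen displacing palladium from C5. No stereocentre is formed: C3, C4 and C7 come unchanged from 21, and the medium is too weakly basic to enolise the carboxylate at C3. The step needs site selectivity for C5–H over the benzylic C6–H2, the tertiary C4–H and C7–H, and the arene C–H bonds, of which the ortho C–H of the C7 ring (seven-membered palladacycle) is the most serious competitor. This rests on the preference of carboxylate-directed palladation for primary C–H bonds through a six-membered palladacycle, on both β positions being methines, and on the two aryl acetates, which make the rings poor partners for electrophilic palladation and oxidation and slow ionisation at C7.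

Step 12
Reactants: 22 (3S,4R)-4-(4-acetoxy-3-methoxybenzyl)-3-[(S)-(4-acetoxy-3-methoxyphenyl)[(tert-butyldimethylsilyl)oxy]methyl]dihydrofuran-2(3H)-one
Product: 23 (3S,4R)-3-[(S)-[(tert-butyldimethylsilyl)oxy](4-hydroxy-3-methoxyphenyl)methyl]-4-(4-hydroxy-3-methoxybenzyl)dihydrofuran-2(3H)-one
Conditions: pyrrolidine (3 equiv), MeCN, 0 °C; pH 5 buffer
Reagents that add atoms: none
Why: Aminolysis of the two aryl acetates by pyrrolidine, which should be far faster than attack on the γ-lactone, while the silyl ether at C7 rules out retro-aldol cleavage during this mildly basic step.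

Step 13
Reactants: 23 (3S,4R)-3-[(S)-[(tert-butyldimethylsilyl)oxy](4-hydroxy-3-methoxyphenyl)methyl]-4-(4-hydroxy-3-methoxybenzyl)dihydrofuran-2(3H)-one
Product: 24 (3S,4R)-4-(4-hydroxy-3-methoxybenzyl)-3-[(S)-hydroxy(4-hydroxy-3-methoxyphenyl)methyl]dihydrofuran-2(3H)-one
Conditions: Bu4NF, AcOH (1:1), THF, 0 °C to rt
Reagents that add atoms: none
Why: Fluoride desilylation buffered with acetic acid to near neutrality, so that the free p-hydroxybenzylic β-hydroxy lactone is exposed to neither base nor acid.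

Compound list
1 | eugenol (4-allyl-2-methoxyphenol) | C=CCc1ccc(O)c(OC)c1 | starting material
2 | 4-allyl-1-(benzyloxy)-2-methoxybenzene | C=CCc1ccc(OCc2ccccc2)c(OC)c1 | intermediate
3 | methyl acrylate | C=CC(=O)OC | starting material
4 | methyl (E)-4-[4-(benzyloxy)-3-methoxyphenyl]but-2-enoate | COC(=O)/C=C/Cc1ccc(OCc2ccccc2)c(OC)c1 | intermediate
5 | bromomagnesium (Z)-enolate of 6 | Br[Mg]O/C(OC)=C\[C@H](C)Cc1ccc(OCc2ccccc2)c(OC)c1 | intermediate
6 | methyl (R)-4-[4-(benzyloxy)-3-methoxyphenyl]-3-methylbutanoate | COC(=O)C[C@H](C)Cc1ccc(OCc2ccccc2)c(OC)c1 | intermediate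
7 | (R)-4-[4-(benzyloxy)-3-methoxyphenyl]-3-methylbutanoic acid | OC(=O)C[C@H](C)Cc1ccc(OCc2ccccc2)c(OC)c1 | intermediate
8 | (S)-4-benzyloxazolidin-2-one | O=C1N[C@@H](Cc2ccccc2)CO1 | starting material
9 | mixed anhydride of 7 with pivalic acid | CC(C)(C)C(=O)OC(=O)C[C@H](C)Cc1ccc(OCc2ccccc2)c(OC)c1 | intermediate
10 | (S)-4-benzyl-3-[(R)-4-[4-(benzyloxy)-3-methoxyphenyl]-3-methylbutanoyl]oxazolidin-2-one | O=C1OC[C@H](Cc2ccccc2)N1C(=O)C[C@H](C)Cc1ccc(OCc2ccccc2)c(OC)c1 | intermediate
11 | 4-(benzyloxy)-3-methoxybenzaldehyde (O-benzylvanillin) | O=Cc1ccc(OCc2ccccc2)c(OC)c1 | starting material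
12 | (Z)-dibutylboron enolate of 10 | CCCCB(CCCC)O/C(=C\[C@H](C)Cc1ccc(OCc2ccccc2)c(OC)c1)N1[C@@H](Cc2ccccc2)COC1=O | intermediate
13 | dibutylboron aldolate of 14 | O=C1OC[C@H](Cc2ccccc2)N1C(=O)[C@H]([C@H](OB(CCCC)CCCC)c1ccc(OCc2ccccc2)c(OC)c1)[C@H](C)Cc1ccc(OCc2ccccc2)c(OC)c1 | intermediate
14 | (S)-4-benzyl-3-[(2S,3R)-2-[(S)-[4-(benzyloxy)-3-methoxyphenyl](hydroxy)methyl]-4-[4-(benzyloxy)-3-methoxyphenyl]-3-methylbutanoyl]oxazolidin-2-one | O=C1OC[C@H](Cc2ccccc2)N1C(=O)[C@H]([C@H](O)c1ccc(OCc2ccccc2)c(OC)c1)[C@H](C)Cc1ccc(OCc2ccccc2)c(OC)c1 | intermediate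
15 | peroxy acid corresponding to 16 | OOC(=O)[C@H]([C@H](O)c1ccc(OCc2ccccc2)c(OC)c1)[C@H](C)Cc1ccc(OCc2ccccc2)c(OC)c1 | intermediate
16 | (2S,3R)-2-[(S)-[4-(benzyloxy)-3-methoxyphenyl](hydroxy)methyl]-4-[4-(benzyloxy)-3-methoxyphenyl]-3-methylbutanoic acid | OC(=O)[C@H]([C@H](O)c1ccc(OCc2ccccc2)c(OC)c1)[C@H](C)Cc1ccc(OCc2ccccc2)c(OC)c1 | intermediate
17 | tert-butyldimethylsilyl ester of 18 | CC(C)(C)[Si](C)(C)OC(=O)[C@H]([C@H](O[Si](C)(C)C(C)(C)C)c1ccc(OCc2ccccc2)c(OC)c1)[C@H](C)Cc1ccc(OCc2ccccc2)c(OC)c1 | intermediate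
18 | (2S,3R)-2-[(S)-[4-(benzyloxy)-3-methoxyphenyl][(tert-butyldimethylsilyl)oxy]methyl]-4-[4-(benzyloxy)-3-methoxyphenyl]-3-methylbutanoic acid | OC(=O)[C@H]([C@H](O[Si](C)(C)C(C)(C)C)c1ccc(OCc2ccccc2)c(OC)c1)[C@H](C)Cc1ccc(OCc2ccccc2)c(OC)c1 | intermediate
19 | (2S,3R)-2-[(S)-[(tert-butyldimethylsilyl)oxy](4-hydroxy-3-methoxyphenyl)methyl]-4-(4-hydroxy-3-methoxyphenyl)-3-methylbutanoic acid | OC(=O)[C@H]([C@H](O[Si](C)(C)C(C)(C)C)c1ccc(O)c(OC)c1)[C@H](C)Cc1ccc(O)c(OC)c1 | intermediate
20 | mixed anhydride of 21 with acetic acid | CC(=O)OC(=O)[C@H]([C@H](O[Si](C)(C)C(C)(C)C)c1ccc(OC(C)=O)c(OC)c1)[C@H](C)Cc1ccc(OC(C)=O)c(OC)c1 | intermediate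
21 | (2S,3R)-4-(4-acetoxy-3-methoxyphenyl)-2-[(S)-(4-acetoxy-3-methoxyphenyl)[(tert-butyldimethylsilyl)oxy]methyl]-3-methylbutanoic acid | OC(=O)[C@H]([C@H](O[Si](C)(C)C(C)(C)C)c1ccc(OC(C)=O)c(OC)c1)[C@H](C)Cc1ccc(OC(C)=O)c(OC)c1 | intermediate
22 | (3S,4R)-4-(4-acetoxy-3-methoxybenzyl)-3-[(S)-(4-acetoxy-3-methoxyphenyl)[(tert-butyldimethylsilyl)oxy]methyl]dihydrofuran-2(3H)-one | O=C1OC[C@H](Cc2ccc(OC(C)=O)c(OC)c2)[C@H]1[C@H](O[Si](C)(C)C(C)(C)C)c1ccc(OC(C)=O)c(OC)c1 | intermediate
23 | (3S,4R)-3-[(S)-[(tert-butyldimethylsilyl)oxy](4-hydroxy-3-methoxyphenyl)methyl]-4-(4-hydroxy-3-methoxybenzyl)dihydrofuran-2(3H)-one | O=C1OC[C@H](Cc2ccc(O)c(OC)c2)[C@H]1[C@H](O[Si](C)(C)C(C)(C)C)c1ccc(O)c(OC)c1 | intermediate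
24 | (3S,4R)-4-(4-hydroxy-3-methoxybenzyl)-3-[(S)-hydroxy(4-hydroxy-3-methoxyphenyl)methyl]dihydrofuran-2(3H)-one | COc1cc(C[C@H]2COC(=O)[C@@H]2[C@H](O)c2ccc(O)c(OC)c2)ccc1O | target

Total step count: 13 steps.
Longest linear sequence: 13 steps, from eugenol 1 to 24.

Steps most likely to fail

Step 11 (key step). What may go wrong: palladation or oxidation at an arene C–H or at the benzylic C6–H2 instead of the methyl group, β-hydride loss from the alkylpalladium intermediate, or partial loss of an aryl acetate to the peroxide. The fallback uses known chemistry and brings C5 in at a higher oxidation level. It sets out from 8 and 2. N-Acylation of 8 (n-BuLi, acryloyl chloride, THF, −78 °C) gives (S)-3-acryloyl-4-benzyloxazolidin-2-one F1, and cross-metathesis of F1 with 2 (second-generation Hoveyda–Grubbs catalyst, CH2Cl2, 40 °C) gives the (E)-enoyl imide F2. Auxiliary-controlled conjugate addition of the vinyl cuprate from CH2=CHMgBr and CuBr·SMe2 (THF/Me2S, −78 to −20 °C), anti to the auxiliary benzyl group in the chelated s-cis conformer, gives the (R)-3-vinyl imide F3, whose vinyl CH is the future C5. The boron syn aldol with 11 under the conditions of step 6 gives the aldol adduct F4, and TBSOTf with 2,6-lutidine gives its silyl ether F5. Cleavage of the vinyl group with OsO4 (cat.), NaIO4 and 2,6-lutidine in dioxane/water gives the aldehyde F6. Immediate reduction with NaBH4 in MeOH at −20 °C gives the primary alcohol, which closes onto the imide carbonyl with release of 8 to give the di-O-benzyl silyl lactone F7. Hydrogenolysis (H2, Pd/C, EtOAc) then rejoins the route at 23.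

Step 3. What may go wrong: deprotonation of the doubly activated benzylic methylene of 4 by the Grignard reagent with drift of the double bond toward the arene, or insufficient facial selectivity. The fallback replaces catalytic conjugate addition by auxiliary alkylation and one-carbon homologation. It sets out from 8. Propionylation (n-BuLi, EtCOCl, THF, −78 °C) gives the N-propionyl imide F8. Its sodium enolate (NaN(SiMe3)2, THF, −78 °C) is alkylated with commercial 4-(benzyloxy)-3-methoxybenzyl bromide on the face away from the auxiliary benzyl group to give the alkylated imide F9. LiOH/H2O2 gives the (R)-2-methyl acid F10. Oxalyl chloride with catalytic DMF gives the acid chloride F11, and Me3SiCHN2 gives the diazoketone F12. Wolff rearrangement with PhCO2Ag and Et3N in aqueous THF, which retains configuration at the migrating carbon, rejoins the route at 7.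

Step 13. What may go wrong: retro-aldol cleavage of the C3–C7 bond or loss of water across C3–C7 once the free p-hydroxybenzylic alcohol meets fluoride that is not fully buffered, or sluggish cleavage of the hindered silyl ether. The fallback changes the order of unmasking. It sets out from 22. Desilylation with HF·pyridine in THF/pyridine at 0 °C gives the diacetate alcohol F13, in which the carbinol sits on an electron-poor ring and cannot be pushed out by a phenoxide. Aminolysis of the two aryl acetates with pyrrolidine in MeCN at 0 °C then rejoins the route at 24.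

Further compounds
F1 | step 11 | (S)-3-acryloyl-4-benzyloxazolidin-2-one | C=CC(=O)N1[C@@H](Cc2ccccc2)COC1=O
F2 | step 11 | (S)-4-benzyl-3-[(E)-4-[4-(benzyloxy)-3-methoxyphenyl]but-2-enoyl]oxazolidin-2-one | O=C(/C=C/Cc1ccc(OCc2ccccc2)c(OC)c1)N1[C@@H](Cc2ccccc2)COC1=O
F3 | step 11 | (S)-4-benzyl-3-[(R)-3-[4-(benzyloxy)-3-methoxybenzyl]pent-4-enoyl]oxazolidin-2-one | O=C(C[C@H](C=C)Cc1ccc(OCc2ccccc2)c(OC)c1)N1[C@@H](Cc2ccccc2)COC1=O
F4 | step 11 | (S)-4-benzyl-3-[(2S,3S)-2-[(S)-[4-(benzyloxy)-3-methoxyphenyl](hydroxy)methyl]-3-[4-(benzyloxy)-3-methoxybenzyl]pent-4-enoyl]oxazolidin-2-one | O=C([C@H]([C@H](O)c1ccc(OCc2ccccc2)c(OC)c1)[C@H](C=C)Cc1ccc(OCc2ccccc2)c(OC)c1)N1[C@@H](Cc2ccccc2)COC1=O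
F5 | step 11 | tert-butyldimethylsilyl ether of F4 | O=C([C@H]([C@H](O[Si](C)(C)C(C)(C)C)c1ccc(OCc2ccccc2)c(OC)c1)[C@H](C=C)Cc1ccc(OCc2ccccc2)c(OC)c1)N1[C@@H](Cc2ccccc2)COC1=O
F6 | step 11 | (S)-4-benzyl-3-[(2S,3R)-2-[(S)-[4-(benzyloxy)-3-methoxyphenyl][(tert-butyldimethylsilyl)oxy]methyl]-3-[4-(benzyloxy)-3-methoxybenzyl]-4-oxobutanoyl]oxazolidin-2-one | O=C([C@H]([C@H](O[Si](C)(C)C(C)(C)C)c1ccc(OCc2ccccc2)c(OC)c1)[C@H](C=O)Cc1ccc(OCc2ccccc2)c(OC)c1)N1[C@@H](Cc2ccccc2)COC1=O
F7 | step 11 | (3S,4R)-4-[4-(benzyloxy)-3-methoxybenzyl]-3-[(S)-[4-(benzyloxy)-3-methoxyphenyl][(tert-butyldimethylsilyl)oxy]methyl]dihydrofuran-2(3H)-one | O=C1OC[C@H](Cc2ccc(OCc3ccccc3)c(OC)c2)[C@H]1[C@H](O[Si](C)(C)C(C)(C)C)c1ccc(OCc2ccccc2)c(OC)c1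
F8 | step 3 | (S)-4-benzyl-3-propionyloxazolidin-2-one | CCC(=O)N1[C@@H](Cc2ccccc2)COC1=O
F9 | step 3 | (S)-4-benzyl-3-[(R)-3-[4-(benzyloxy)-3-methoxyphenyl]-2-methylpropanoyl]oxazolidin-2-one | C[C@H](Cc1ccc(OCc2ccccc2)c(OC)c1)C(=O)N1[C@@H](Cc2ccccc2)COC1=O
F10 | step 3 | (R)-3-[4-(benzyloxy)-3-methoxyphenyl]-2-methylpropanoic acid | C[C@H](Cc1ccc(OCc2ccccc2)c(OC)c1)C(=O)O
F11 | step 3 | (R)-3-[4-(benzyloxy)-3-methoxyphenyl]-2-methylpropanoyl chloride | C[C@H](Cc1ccc(OCc2ccccc2)c(OC)c1)C(=O)Cl
F12 | step 3 | (R)-4-[4-(benzyloxy)-3-methoxyphenyl]-1-diazo-3-methylbutan-2-one | C[C@H](Cc1ccc(OCc2ccccc2)c(OC)c1)C(=O)C=[N+]=[N-]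
F13 | step 13 | (3S,4R)-4-(4-acetoxy-3-methoxybenzyl)-3-[(S)-(4-acetoxy-3-methoxyphenyl)(hydroxy)methyl]dihydrofuran-2(3H)-one | O=C1OC[C@H](Cc2ccc(OC(C)=O)c(OC)c2)[C@H]1[C@H](O)c1ccc(OC(C)=O)c(OC)c1
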